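**Plan**

- Locants: C1H2=C2 carries the 4‑oxopentyl chain, C3 the CO2H, C4 the 2‑oxoethyl arm, C5 the formyl group; the ring is O1′, C2′(=C5), C3′=C4′, C5′(CH3)2. Enabling feature: O1′ is bonded to C2′ and to the quaternary C5′, the two carbons flanking the cis C3′=C4′ bond, so C2′–C5′ are the four carbons of an (E)‑4‑methylpenta‑1,3‑dienyl chain on C5 that has taken up O2 at both ends.
- Cuts, in order: C5–CHO (formylation of an enol ether); the C5=C2′ bond and O1′–C2′ back to a hemiketal and then to a 3,6‑dihydro‑1,2‑dioxine, which means C2′–O and C5′–O (diene + O2); C2′=C3′ (Julia–Kocienski); C2–C3 (alkenylation of a lactone enolate); the C4–CH2 bond of the oxoethyl arm (conjugate vinylation).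
- Forward: the ring of 5,6‑dihydro‑2H‑pyran‑2‑one (future carboxyl carbon, C3, C4, C5, C2′) is substituted at C4, then at C3, and opened; the chain is extended to the diene; the six‑membered peroxide closes in the key step and is contracted by base, then acid, to the five‑membered ring; formylation and deprotection finish.
- Stereochemistry: C4 comes from a rhodium/(R)‑BINAP conjugate addition; C3 from trans‑selective alkenylation on the lactone; the peroxide CH is uncontrolled and erased; C5=C2′ settles thermodynamically.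

Key step: step 10

Remark on the chemistry: the C5=C2′ bond of the target is a push–pull (β‑alkoxy enal) alkene of low rotational barrier; its (E) geometry (formyl anti to O1′, C4 next to O1′) is assumed to be the thermodynamic one and is reached by equilibration, not set kinetically.

**Route**

Step 1
Reactants: 1 2-(2-bromoethyl)-2-methyl-1,3-dioxolane; 2 2,3-dibromoprop-1-ene
Product: 4 2-(4-bromopent-4-en-1-yl)-2-methyl-1,3-dioxolane, via Grignard reagent 3 (not isolated)
Conditions: Mg, THF, 20–25 °C; then 2, Li2CuCl4 (3 mol %), THF, −20 → 0 °C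
Reagents that add atoms: none
Why: Copper‑catalysed Grignard allylic substitution, in which the allylic C–Br of 2 is displaced (SN2 and SN2′ give the same 2‑bromo‑1‑alkene) while the vinylic C–Br stays inert and the ketal‑bearing Grignard reagent is stable below 25 °C; no stereocentre is involved.

Step 2
Reactants: 5 5,6-dihydro-2H-pyran-2-one; 6 potassium ethenyltrifluoroborate
Product: 7 (4R)-4-ethenyltetrahydro-2H-pyran-2-one
Conditions: [Rh(cod)2]PF6 (3 mol %), (R)-BINAP (3.3 mol %), toluene/H2O 4:1, 100 °C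
Reagents that add atoms: none
Why: Hayashi–Miyaura reaction, in which the vinyl–rhodium species adds 1,4 to the cyclic enoate and the BINAP ligand differentiates the enantiotopic faces at C4, (R)-BINAP being chosen because the established model for six‑membered cyclic acceptors ((S)-ligand gives (S)-3-substituted cyclohexanones) predicts the (4R)-vinyl lactone.

Step 3
Reactants: 7 (4R)-4-ethenyltetrahydro-2H-pyran-2-one; 8 dioxygen
Product: 9 2-[(4S)-2-oxotetrahydro-2H-pyran-4-yl]acetaldehyde
Conditions: PdCl2(PhCN)2 (12 mol %), CuCl2·2H2O (12 mol %), AgNO2 (6 mol %), t-BuOH/MeNO2 15:1, O2 (1 atm), 20 °C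
Reagents that add atoms: none
Why: Nitrite‑co‑catalysed, aldehyde‑selective (anti‑Markovnikov) Wacker oxidation of the terminal alkene, chosen because it gives the aldehyde without passing through a free 2‑hydroxyethyl arm that could translactonise and so racemise C4; the stereocentre is untouched and its descriptor changes from R to S only through the priority rules.

Step 4
Reactants: 9 2-[(4S)-2-oxotetrahydro-2H-pyran-4-yl]acetaldehyde
Product: 10 (4S)-4-(1,3-dioxolan-2-ylmethyl)tetrahydro-2H-pyran-2-one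
Conditions: Me3SiOCH2CH2OSiMe3 (1.2 equiv), Me3SiOTf (2 mol %), CH2Cl2, −78 °C; pyridine quench
Reagents that add atoms: 1,2-bis(trimethylsilyloxy)ethane, C[Si](C)(C)OCCO[Si](C)(C)C
Why: Acetalisation under Noyori conditions (silyl triflate catalysis, aprotic, low temperature) converts the aldehyde chemoselectively and leaves the lactone closed because neither free alcohol nor water is present.

Step 5
Reactants: 10 (4S)-4-(1,3-dioxolan-2-ylmethyl)tetrahydro-2H-pyran-2-one; 4 2-(4-bromopent-4-en-1-yl)-2-methyl-1,3-dioxolane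
Product: 13 (3R,4S)-4-(1,3-dioxolan-2-ylmethyl)-3-[5-(2-methyl-1,3-dioxolan-2-yl)pent-1-en-2-yl]tetrahydro-2H-pyran-2-one, via lithium enolate 11 (not isolated), via chlorozinc enolate 12 (not isolated)
Conditions: LiN(SiMe3)2 (1.1 equiv), THF, −78 °C; ZnCl2 (1.2 equiv), −78 → 0 °C; then 4, Pd(dba)2 (5 mol %), P(t-Bu)3 (5 mol %), THF, 25 °C
Reagents that add atoms: none
Why: Palladium‑catalysed α‑alkenylation of an ester enolate (Negishi‑type coupling of the zinc enolate after oxidative addition of the 2‑bromo‑1‑alkene to zerovalent palladium), in which the C–C bond forms on the lactone face anti to the C4 side chain and so sets C3 as (R), trans to C4, while the weakly basic zinc enolate neither epimerises the product nor moves the new double bond into conjugation.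

Step 6
Reactants: 13 (3R,4S)-4-(1,3-dioxolan-2-ylmethyl)-3-[5-(2-methyl-1,3-dioxolan-2-yl)pent-1-en-2-yl]tetrahydro-2H-pyran-2-one
Product: 15 4-methoxybenzyl (2R,3S)-3-(1,3-dioxolan-2-ylmethyl)-5-hydroxy-2-[5-(2-methyl-1,3-dioxolan-2-yl)pent-1-en-2-yl]pentanoate, via potassium carboxylate 14 (not isolated)
Conditions: KOH (1.05 equiv), THF/H2O, 0 °C; evaporate to dryness; 4-MeOC6H4CH2Cl, Bu4NI (10 mol %), DMF, 20 °C
Reagents that add atoms: potassium hydroxide, [K+].[OH-]; 4-methoxybenzyl chloride, COc1ccc(CCl)cc1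
Why: Lactone saponification followed by SN2 O‑alkylation of the carboxylate, in which hydroxide attacks the acyl carbon far faster than it removes the C3 proton and the carboxylate no longer acidifies C3, so both stereocentres are kept; the hydroxy ester is used at once to forestall relactonisation.

Step 7
Reactants: 15 4-methoxybenzyl (2R,3S)-3-(1,3-dioxolan-2-ylmethyl)-5-hydroxy-2-[5-(2-methyl-1,3-dioxolan-2-yl)pent-1-en-2-yl]pentanoate
Product: 16 4-methoxybenzyl (2R,3R)-3-(1,3-dioxolan-2-ylmethyl)-2-[5-(2-methyl-1,3-dioxolan-2-yl)pent-1-en-2-yl]-5-[(1-phenyl-1H-tetrazol-5-yl)sulfanyl]pentanoate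
Conditions: 1-phenyl-1H-tetrazole-5-thiol, PPh3, DIAD, THF, 0 → 20 °C
Reagents that add atoms: 1-phenyl-1H-tetrazole-5-thiol, Sc1nnnn1-c1ccccc1
Why: Mitsunobu reaction, in which the primary alcohol is activated as its alkoxyphosphonium salt and displaced by the acidic tetrazolethiol under neutral conditions that leave the ester, the acetals and C3 untouched (the descriptor at C3 of the pentanoate changes only through the priority rules).

Step 8
Reactants: 16 4-methoxybenzyl (2R,3R)-3-(1,3-dioxolan-2-ylmethyl)-2-[5-(2-methyl-1,3-dioxolan-2-yl)pent-1-en-2-yl]-5-[(1-phenyl-1H-tetrazol-5-yl)sulfanyl]pentanoate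
Product: 17 4-methoxybenzyl (2R,3R)-3-(1,3-dioxolan-2-ylmethyl)-2-[5-(2-methyl-1,3-dioxolan-2-yl)pent-1-en-2-yl]-5-[(1-phenyl-1H-tetrazol-5-yl)sulfonyl]pentanoate
Conditions: (NH4)6Mo7O24·4H2O (10 mol %), 30 % H2O2, EtOH, 0 → 20 °C
Reagents that add atoms: hydrogen peroxide, OO
Why: Molybdate‑catalysed peroxide oxidation of the sulfide through the sulfoxide to the sulfone, the peroxomolybdate being electrophilic toward sulfur but too weak to epoxidise the hindered 1,1‑disubstituted alkene.

Step 9
Reactants: 17 4-methoxybenzyl (2R,3R)-3-(1,3-dioxolan-2-ylmethyl)-2-[5-(2-methyl-1,3-dioxolan-2-yl)pent-1-en-2-yl]-5-[(1-phenyl-1H-tetrazol-5-yl)sulfonyl]pentanoate; 18 3-methylbut-2-enal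
Product: 20 4-methoxybenzyl (2R,3S,5E)-3-(1,3-dioxolan-2-ylmethyl)-8-methyl-2-[5-(2-methyl-1,3-dioxolan-2-yl)pent-1-en-2-yl]nona-5,7-dienoate, via potassium sulfonyl carbanion 19 (not isolated)
Conditions: KN(SiMe3)2 (1.05 equiv), DME, −78 °C, 20 min; then 18, −78 → 20 °C
Reagents that add atoms: none
Why: Julia–Kocienski olefination, in which the metalated phenyltetrazolyl sulfone adds to the enal and Smiles rearrangement with loss of SO2 and tetrazololate forms the C2′=C3′ bond with the (E) preference typical of these sulfones with a potassium counter‑ion in DME, the sulfonyl CH2 being deprotonated faster than the hindered tertiary C3–H so that C3 should not epimerise.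

Step 10
Reactants: 20 4-methoxybenzyl (2R,3S,5E)-3-(1,3-dioxolan-2-ylmethyl)-8-methyl-2-[5-(2-methyl-1,3-dioxolan-2-yl)pent-1-en-2-yl]nona-5,7-dienoate; 8 dioxygen
Product: 21 4-methoxybenzyl (2R,3S)-4-(6,6-dimethyl-3,6-dihydro-1,2-dioxin-3-yl)-3-(1,3-dioxolan-2-ylmethyl)-2-[5-(2-methyl-1,3-dioxolan-2-yl)pent-1-en-2-yl]butanoate (both epimers at the dioxine CH)
Conditions: O2, 5,10,15,20-tetraphenylporphyrin (1 mol %), white LED, CH2Cl2, −30 °C
Reagents that add atoms: none
Why: Photosensitised singlet oxygen adds suprafacially to C2′ and C5′ of the s‑cis diene in a concerted, possibly asynchronous (4+2) cycloaddition that forms both C–O bonds and moves the double bond to C3′=C4′, which is thereby locked cis inside the new ring. The closest known reaction type is the dye‑sensitised photooxygenation of acyclic 1,3‑dienes, terpenoid 4‑methylpenta‑1,3‑dienyl chains included, to 3,6‑dihydro‑1,2‑dioxines. The six‑membered peroxide ring closes by this (4+2) mode, both new bonds going to one O2 molecule in a single pericyclic event. The one new stereocentre, the peroxide‑bearing C2′, has no effective controlling element because C4 lies in a flexible 1,3‑relationship, so both epimers are expected, which is harmless since C2′ becomes a carbonyl carbon in step 11. The selectivity needed is cycloaddition over the Schenck ene reaction at the Me2C=CH terminus and at the C1=C2 methylene, and over attack on the anisyl ring: the (E) C2′=C3′ geometry leaves only H and one methyl as inside groups so the s‑cis conformer is reachable, the conjugated diene is the most electron‑rich π‑system, the 1,1‑disubstituted alkene and the arene react far more slowly, and low temperature in an aprotic medium further disfavours ene pathways.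

Step 11
Reactants: 21 4-methoxybenzyl (2R,3S)-4-(6,6-dimethyl-3,6-dihydro-1,2-dioxin-3-yl)-3-(1,3-dioxolan-2-ylmethyl)-2-[5-(2-methyl-1,3-dioxolan-2-yl)pent-1-en-2-yl]butanoate
Product: 23 4-methoxybenzyl (2R,3R)-3-(1,3-dioxolan-2-ylmethyl)-4-(2-hydroxy-5,5-dimethyl-2,5-dihydrofuran-2-yl)-2-[5-(2-methyl-1,3-dioxolan-2-yl)pent-1-en-2-yl]butanoate (both hemiketal epimers), via cis-hydroxyenone 22 (not isolated)
Conditions: Et3N (0.5 equiv), CH2Cl2, 0 → 20 °C
Reagents that add atoms: none
Why: Kornblum–DeLaMare rearrangement, in which the amine removes the only proton α to the peroxide (C2′–H, since C5′ is quaternary), the O–O bond breaks to give the C2′ ketone and the C5′ tertiary alcohol across the cis C3′=C4′ bond, and the hydroxyl then adds to the ketone to close the five‑membered hemiketal, whose new centre is uncontrolled and is removed in step 12.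

Step 12
Reactants: 23 4-methoxybenzyl (2R,3R)-3-(1,3-dioxolan-2-ylmethyl)-4-(2-hydroxy-5,5-dimethyl-2,5-dihydrofuran-2-yl)-2-[5-(2-methyl-1,3-dioxolan-2-yl)pent-1-en-2-yl]butanoate
Product: 24 4-methoxybenzyl (2R,3R,4Z)-4-(5,5-dimethylfuran-2(5H)-ylidene)-3-(1,3-dioxolan-2-ylmethyl)-2-[5-(2-methyl-1,3-dioxolan-2-yl)pent-1-en-2-yl]butanoate
Conditions: pyridinium p-toluenesulfonate (5 mol %), 4 Å molecular sieves, toluene, 40 °C; Et3N quench, filtration through basic alumina, used at once
Reagents that add atoms: none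
Why: Acid‑catalysed dehydration of a cyclic hemiketal, in which ionisation gives an allylic oxocarbenium ion that can lose a proton only from C5 (the gem‑dimethyl carbon blocks aromatisation to a furan) to give the exocyclic dienol ether, expected mainly as the less crowded (Z) isomer with C4 next to the ring oxygen.

Step 13
Reactants: 24 4-methoxybenzyl (2R,3R,4Z)-4-(5,5-dimethylfuran-2(5H)-ylidene)-3-(1,3-dioxolan-2-ylmethyl)-2-[5-(2-methyl-1,3-dioxolan-2-yl)pent-1-en-2-yl]butanoate
Product: 25 4-methoxybenzyl (2R,3S,4E)-4-(5,5-dimethylfuran-2(5H)-ylidene)-3-(1,3-dioxolan-2-ylmethyl)-2-[5-(2-methyl-1,3-dioxolan-2-yl)pent-1-en-2-yl]-5-oxopentanoate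
Conditions: [Me2N=CHCl]Cl (1.5 equiv), DMF/CH2Cl2, 0 °C; then aq. NaOAc, 20 °C
Reagents that add atoms: (chloromethylene)dimethyliminium chloride, C[N+](C)=CCl.[Cl-]; water, O
Why: Vilsmeier–Haack formylation of an enol ether, in which the chloroiminium ion attacks C5, the only carbon made nucleophilic by O1′ (the resulting cation is at once an oxocarbenium and an allyl cation), loss of the C5 proton gives the vinylogous iminium salt, and buffered hydrolysis releases the β‑alkoxy enal, whose push–pull C5=C2′ bond should equilibrate to the (E) isomer.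

Step 14
Reactants: 25 4-methoxybenzyl (2R,3S,4E)-4-(5,5-dimethylfuran-2(5H)-ylidene)-3-(1,3-dioxolan-2-ylmethyl)-2-[5-(2-methyl-1,3-dioxolan-2-yl)pent-1-en-2-yl]-5-oxopentanoate
Product: 26 (2R,3S,4E)-4-(5,5-dimethylfuran-2(5H)-ylidene)-5-oxo-3-(2-oxoethyl)-2-(6-oxohept-1-en-2-yl)pentanoic acid
Conditions: CF3CO2H/CH2Cl2 1:4, anisole (5 equiv), 0 °C; then H2O/THF added, 20 °C
Reagents that add atoms: water, O
Why: Acidolysis of the 4‑methoxybenzyl ester (SN1 loss of the benzyl cation, captured by anisole) followed in the same flask by hydrolysis of both dioxolanes, conditions that the vinylogous formate and the 1,1‑disubstituted alkene should tolerate, under which neither C3 nor C4 can epimerise, and under which the push–pull alkene rests in its (E) form.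

**Compound list**

1 | 2-(2-bromoethyl)-2-methyl-1,3-dioxolane | CC1(CCBr)OCCO1 | starting material
2 | 2,3-dibromoprop-1-ene | C=C(Br)CBr | starting material
3 | [2-(2-methyl-1,3-dioxolan-2-yl)ethyl]magnesium bromide | CC1(CC[Mg]Br)OCCO1 | intermediate
4 | 2-(4-bromopent-4-en-1-yl)-2-methyl-1,3-dioxolane | C=C(Br)CCCC1(C)OCCO1 | intermediate
5 | 5,6-dihydro-2H-pyran-2-one | O=C1C=CCCO1 | starting material
6 | potassium ethenyltrifluoroborate | C=C[B-](F)(F)F.[K+] | starting material
7 | (4R)-4-ethenyltetrahydro-2H-pyran-2-one | O=C1C[C@H](C=C)CCO1 | intermediate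
8 | dioxygen | O=O | starting material
9 | 2-[(4S)-2-oxotetrahydro-2H-pyran-4-yl]acetaldehyde | O=C1C[C@H](CC=O)CCO1 | intermediate
10 | (4S)-4-(1,3-dioxolan-2-ylmethyl)tetrahydro-2H-pyran-2-one | O=C1C[C@H](CC2OCCO2)CCO1 | intermediate
11 | lithium (4S)-4-(1,3-dioxolan-2-ylmethyl)-5,6-dihydro-4H-pyran-2-olate | [Li+].[O-]C1=C[C@H](CC2OCCO2)CCO1 | intermediate
12 | chloro{[(4S)-4-(1,3-dioxolan-2-ylmethyl)-5,6-dihydro-4H-pyran-2-yl]oxy}zinc | Cl[Zn]OC1=C[C@H](CC2OCCO2)CCO1 | intermediate
13 | (3R,4S)-4-(1,3-dioxolan-2-ylmethyl)-3-[5-(2-methyl-1,3-dioxolan-2-yl)pent-1-en-2-yl]tetrahydro-2H-pyran-2-one (trans) | C=C(CCCC1(C)OCCO1)[C@@H]2C(=O)OCC[C@H]2CC3OCCO3 | intermediate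
14 | potassium (2R,3S)-3-(1,3-dioxolan-2-ylmethyl)-5-hydroxy-2-[5-(2-methyl-1,3-dioxolan-2-yl)pent-1-en-2-yl]pentanoate | C=C(CCCC1(C)OCCO1)[C@H](C(=O)[O-])[C@H](CC2OCCO2)CCO.[K+] | intermediate
15 | 4-methoxybenzyl (2R,3S)-3-(1,3-dioxolan-2-ylmethyl)-5-hydroxy-2-[5-(2-methyl-1,3-dioxolan-2-yl)pent-1-en-2-yl]pentanoate | C=C(CCCC1(C)OCCO1)[C@H](C(=O)OCc2ccc(OC)cc2)[C@H](CC3OCCO3)CCO | intermediate
16 | 4-methoxybenzyl (2R,3R)-3-(1,3-dioxolan-2-ylmethyl)-2-[5-(2-methyl-1,3-dioxolan-2-yl)pent-1-en-2-yl]-5-[(1-phenyl-1H-tetrazol-5-yl)sulfanyl]pentanoate | C=C(CCCC1(C)OCCO1)[C@H](C(=O)OCc2ccc(OC)cc2)[C@H](CC3OCCO3)CCSc4nnnn4-c5ccccc5 | intermediate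
17 | 4-methoxybenzyl (2R,3R)-3-(1,3-dioxolan-2-ylmethyl)-2-[5-(2-methyl-1,3-dioxolan-2-yl)pent-1-en-2-yl]-5-[(1-phenyl-1H-tetrazol-5-yl)sulfonyl]pentanoate | C=C(CCCC1(C)OCCO1)[C@H](C(=O)OCc2ccc(OC)cc2)[C@H](CC3OCCO3)CCS(=O)(=O)c4nnnn4-c5ccccc5 | intermediate
18 | 3-methylbut-2-enal | CC(C)=CC=O | starting material
19 | potassium salt of the α-sulfonyl carbanion of 17 | C=C(CCCC1(C)OCCO1)[C@H](C(=O)OCc2ccc(OC)cc2)[C@H](CC3OCCO3)C[CH-]S(=O)(=O)c4nnnn4-c5ccccc5.[K+] | intermediate
20 | 4-methoxybenzyl (2R,3S,5E)-3-(1,3-dioxolan-2-ylmethyl)-8-methyl-2-[5-(2-methyl-1,3-dioxolan-2-yl)pent-1-en-2-yl]nona-5,7-dienoate | C=C(CCCC1(C)OCCO1)[C@H](C(=O)OCc2ccc(OC)cc2)[C@H](CC3OCCO3)C/C=C/C=C(C)C | intermediate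
21 | 4-methoxybenzyl (2R,3S)-4-(6,6-dimethyl-3,6-dihydro-1,2-dioxin-3-yl)-3-(1,3-dioxolan-2-ylmethyl)-2-[5-(2-methyl-1,3-dioxolan-2-yl)pent-1-en-2-yl]butanoate (both epimers at the dioxine CH) | C=C(CCCC1(C)OCCO1)[C@H](C(=O)OCc2ccc(OC)cc2)[C@H](CC3OCCO3)CC4C=CC(C)(C)OO4 | intermediate
22 | 4-methoxybenzyl (2R,3R,6Z)-3-(1,3-dioxolan-2-ylmethyl)-8-hydroxy-8-methyl-2-[5-(2-methyl-1,3-dioxolan-2-yl)pent-1-en-2-yl]-5-oxonon-6-enoate | C=C(CCCC1(C)OCCO1)[C@H](C(=O)OCc2ccc(OC)cc2)[C@H](CC3OCCO3)CC(=O)/C=C\C(C)(C)O | intermediate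
23 | 4-methoxybenzyl (2R,3R)-3-(1,3-dioxolan-2-ylmethyl)-4-(2-hydroxy-5,5-dimethyl-2,5-dihydrofuran-2-yl)-2-[5-(2-methyl-1,3-dioxolan-2-yl)pent-1-en-2-yl]butanoate (both hemiketal epimers) | C=C(CCCC1(C)OCCO1)[C@H](C(=O)OCc2ccc(OC)cc2)[C@H](CC3OCCO3)CC4(O)C=CC(C)(C)O4 | intermediate
24 | 4-methoxybenzyl (2R,3R,4Z)-4-(5,5-dimethylfuran-2(5H)-ylidene)-3-(1,3-dioxolan-2-ylmethyl)-2-[5-(2-methyl-1,3-dioxolan-2-yl)pent-1-en-2-yl]butanoate | C=C(CCCC1(C)OCCO1)[C@H](C(=O)OCc2ccc(OC)cc2)[C@H](CC3OCCO3)/C=C4/C=CC(C)(C)O4 | intermediate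
25 | 4-methoxybenzyl (2R,3S,4E)-4-(5,5-dimethylfuran-2(5H)-ylidene)-3-(1,3-dioxolan-2-ylmethyl)-2-[5-(2-methyl-1,3-dioxolan-2-yl)pent-1-en-2-yl]-5-oxopentanoate | C=C(CCCC1(C)OCCO1)[C@H](C(=O)OCc2ccc(OC)cc2)[C@H](CC3OCCO3)/C(C=O)=C4/C=CC(C)(C)O4 | intermediate
26 | (2R,3S,4E)-4-(5,5-dimethylfuran-2(5H)-ylidene)-5-oxo-3-(2-oxoethyl)-2-(6-oxohept-1-en-2-yl)pentanoic acid | C=C(CCCC(C)=O)[C@H](C(=O)O)[C@H](CC=O)/C(C=O)=C1/C=CC(C)(C)O1 | target

**Step count and risks**

Total step count: 14. Longest linear sequence: 13 (steps 2–14); step 1 supplies bromide 4, which enters at step 5.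

Steps most likely to fail:

1. Step 10. The ene reaction (hydrogen abstraction from a methyl of the Me2C=CH terminus, or from the allylic positions of C1=C2) may outrun the cycloaddition because the inside methyl penalises the s‑cis conformer; allylic hydroperoxides would then form in place of the dioxine. Fallback from 15, returning at 23, without any peroxide: alcohol 15 is oxidised with Dess–Martin periodinane (NaHCO3, CH2Cl2) to the 5‑oxopentanoate aldehyde F1. The dilithio derivative of 2‑methylbut‑3‑yn‑2‑ol (n‑BuLi, THF, −78 °C) is added to give the alkynediol F2. MnO2 (CH2Cl2) oxidises only the propargylic secondary alcohol to the hydroxy‑ynone F3. Lindlar semihydrogenation (Pd/CaCO3 poisoned with Pb(OAc)2, quinoline, H2, EtOAc) gives the cis‑hydroxyenone 22, which closes to hemiketal 23 and continues with step 12.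

2. Step 5. Transmetalation and reductive elimination at the hindered secondary zinc enolate may be slow, leaving room for enolate self‑condensation or for migration of the new double bond into conjugation with the lactone. Fallback from 10 and 4, returning at 13, with the polarity inverted: the lithium enolate 11 is brominated (N‑bromosuccinimide, THF, −78 °C) to the α‑bromolactone F4. Bromide 4 is converted with Mg (THF) into the alkenylmagnesium bromide F5 and with ZnCl2 into the alkenylzinc chloride F6. A nickel‑catalysed, radical‑type Negishi coupling of F4 with F6 (NiCl2(dme), 4,4′‑di‑tert‑butyl‑2,2′‑bipyridine, THF/DMA, 0 °C), of the kind known for secondary α‑bromo carbonyl compounds with alkenyl nucleophiles, should give 13, the planar α‑acyl radical being captured trans to the C4 side chain.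

3. Step 13. Protonation of the dienol ether by the HCl released, followed by oligomerisation or ring opening, may be faster than C‑formylation, and the chloroiminium ion may also attack a dioxolane. Fallback from 23, returning at 25, in which the formyl carbon is attached before the ring is dehydrated: hemiketal 23, in equilibrium with open‑chain 22, is condensed at the C5 methylene with tert‑butoxybis(dimethylamino)methane (Bredereck's reagent, toluene, 60 °C) to the enaminone F7. Mild aqueous acid (AcOH/H2O/THF, 20 °C) lets the tertiary hydroxyl add to C2′ of the vinylogous amide, water is lost, and the resulting vinylogous iminium ether is hydrolysed with loss of dimethylamine to 25.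

Further compounds
F1 | step 10 | 4-methoxybenzyl (2R,3S)-3-(1,3-dioxolan-2-ylmethyl)-2-[5-(2-methyl-1,3-dioxolan-2-yl)pent-1-en-2-yl]-5-oxopentanoate | C=C(CCCC1(C)OCCO1)[C@H](C(=O)OCc2ccc(OC)cc2)[C@H](CC3OCCO3)CC=O
F2 | step 10 | 4-methoxybenzyl (2R,3S)-3-(1,3-dioxolan-2-ylmethyl)-5,8-dihydroxy-8-methyl-2-[5-(2-methyl-1,3-dioxolan-2-yl)pent-1-en-2-yl]non-6-ynoate (both C5 epimers) | C=C(CCCC1(C)OCCO1)[C@H](C(=O)OCc2ccc(OC)cc2)[C@H](CC3OCCO3)CC(O)C#CC(C)(C)O
F3 | step 10 | 4-methoxybenzyl (2R,3R)-3-(1,3-dioxolan-2-ylmethyl)-8-hydroxy-8-methyl-2-[5-(2-methyl-1,3-dioxolan-2-yl)pent-1-en-2-yl]-5-oxonon-6-ynoate | C=C(CCCC1(C)OCCO1)[C@H](C(=O)OCc2ccc(OC)cc2)[C@H](CC3OCCO3)CC(=O)C#CC(C)(C)O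
F4 | step 5 | (4S)-3-bromo-4-(1,3-dioxolan-2-ylmethyl)tetrahydro-2H-pyran-2-one (both C3 epimers) | O=C1C(Br)[C@H](CC2OCCO2)CCO1
F5 | step 5 | [5-(2-methyl-1,3-dioxolan-2-yl)pent-1-en-2-yl]magnesium bromide | C=C([Mg]Br)CCCC1(C)OCCO1
F6 | step 5 | chloro[5-(2-methyl-1,3-dioxolan-2-yl)pent-1-en-2-yl]zinc | C=C([Zn]Cl)CCCC1(C)OCCO1
F7 | step 13 | 4-methoxybenzyl (2R,3S,6Z)-4-[(dimethylamino)methylidene]-3-(1,3-dioxolan-2-ylmethyl)-8-hydroxy-8-methyl-2-[5-(2-methyl-1,3-dioxolan-2-yl)pent-1-en-2-yl]-5-oxonon-6-enoate (aminomethylidene geometry undefined) | C=C(CCCC1(C)OCCO1)[C@H](C(=O)OCc2ccc(OC)cc2)[C@H](CC3OCCO3)C(=CN(C)C)C(=O)/C=C\C(C)(C)O
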